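| flask | left-handed substrate | right-handed substrate | partner | free catalyst | remark | time |
|---|---|---|---|---|---|---|
| blue | 0.11 M | 0.11 M | 0.132 M | 22 mM | the very flask that is asked about, followed so far |  |
| grey | 0.17 M | 0.17 M | 0.132 M | 22 mM | run made earlier |  |
| flask | 0.11 M | 0.11 M | 0.132 M | 22 mM |  | 15 min |

| run | time / min | left-handed substrate / % | right-handed substrate / % |
|---|---|---|---|
| blue | 1.33 | 29.3 | 45.6 |
| blue | 2.50 | 23.3 | 43.1 |
| blue | 4.00 | 19.7 | 41.9 |
| blue | 5.00 | 17.7 | 42.2 |
| blue | 6.00 | 18.2 | 40.6 |
| grey | 0.833 | 35.6 | 47.2 |
| grey | 1.50 | 30.4 | 45.7 |
| grey | 3.00 | 26.1 | 43.4 |
| grey | 6.00 | 23.6 | 44.0 |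
| grey | 10.0 | 23.2 | 43.1 |

(each reading ± 0.5 percentage points)

- free catalyst is single-handed; left-handed substrate and right-handed substrate are mirror images of each other, charged as a racemate, each of them at the stated concentration
- an excess is the difference of the two amounts in percent of their sum
- an excess is below zero if the other one leads

* part of the left-handed substrate and right-handed substrate charged together that has reacted at 15 min
* excess of left-handed product over right-handed product in the product at 15 min
* excess of right-handed substrate over left-handed substrate among what is left of the two at 15 min

Early in the blue run, at 1.33 min, less left-handed substrate (29.3%) stood than right-handed substrate (45.6%), and this kinetic resolution still showed in the last blue reading. The readings hold no product, so I reckoned from what had gone from each substrate, with amounts in percent of the two together charged: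

ledger = ([right-handed substrate] − [left-handed substrate]) / (100% − [left-handed substrate] − [right-handed substrate])

blue, 6.00 min: (40.6% − 18.2%) / (100% − 18.2% − 40.6%) = 54.4%

I called this the ledger: the excess of left-handed product if each product keeps the hand it was made with.

I turned the question round: what must be true for eP to be zero? One way is equal substrates, but the blue readings at 6.00 min stood 22 percentage points apart, with a scatter of 0.5 points. Another way is left-handed product changing hand after it is made, on a time short against 15 min. The blue readings hold substrates and no product, so they did not tell me how far blue stood from that, and I took the ledger as eP on the condition that each product keeps its hand.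

The forecast gave c 42.7%, eP 57% and eS 42.5%: “Hence c≈42.7%, with product about 33.5 versus 9.2.” My ledger, read at an earlier time, stood lower than its eP.

The flask gave c 45.9%, eP 0.121% and eS 47.6%.

    2 free catalyst → spent catalyst (k = 0.0980 M⁻¹ s⁻¹)
    partner → decomposed reagent (k = 8.00 × 10⁻⁴ s⁻¹)
    partner + free catalyst + left-handed substrate → free catalyst + left-handed product (k = 3.70 M⁻² s⁻¹)
    left-handed product ⇌ right-handed product (k = 0.0110 s⁻¹)
    partner + free catalyst + right-handed substrate → free catalyst + right-handed product (k = 0.660 M⁻² s⁻¹)

At 15 min the flask's left-handed and right-handed substrates, 14.2% and 39.9%, put the ledger at 56.1%, far above the flask's eP of 0.121%. The half-life of left-handed product by racemization, its forward step with the way back not counted, was 1.1 min, short against 15 min. In the neighbour charged with [partner] 0.33 M, the left-handed and right-handed substrates stood at 0.547% and 22.3% at 15.0 min, so the ledger gives 28.2%. The computed eP of that neighbour was −0.258%.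

The data stem from a simulated flask for substances that don't exist; the scatter is artificial.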